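The route rests on cutting the butenolide (ring O6–C12–C11=C7–C6) at its carbonyl-to-α-carbon bond C12–C11. In the key step an alkoxycarbonyl radical on O6 closes this ring by attacking the central carbon of an exocyclic allene C7=C11=C13 on the preformed ten-membered ring, and copper diacetate turns the resulting allyl radical into the C13 acetate. One operation thus delivers the lactone, the tetrasubstituted C7=C11 olefin and the acetoxymethyl group; it exploits the fact that a 2-(acyloxymethyl)but-2-enolide is an allene plus a carbonyl plus acetate. The precursor is a macrocyclic α-allenol peroxyoxalate, reached by a Nozaki–Hiyama allenylation that closes the carbocycle.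

Key step: step 16

Remark on the chemistry: germacrane numbering of the target is used for all intermediates (ring C1–C10, lactone carbons C11–C13 with C12 the carbonyl, C14 on C10, C15 the methyl on C4); the target is the 1R,4R,5S,6S,8S,10S isomer with a 2Z olefin, and (Z)-3-methylpent-2-en-4-yn-1-ol is taken as a commercial starting material.

Step 1
Reactants: 1 (Z)-3-methylpent-2-en-4-yn-1-ol
Product: 2 ethynyl epoxy alcohol
Conditions: Ti(OiPr)4 (10 mol %), L-(+)-diethyl tartrate (12 mol %), tBuOOH, 4 Å MS, CH2Cl2, −20 °C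
Reagents that add atoms: tert-butyl hydroperoxide CC(C)(C)OO
Why: Sharpless asymmetric epoxidation of the Z-trisubstituted allylic alcohol with the L-(+)-tartrate delivers oxygen to the face that gives the 4R,5S epoxide (the sense known for nerol), and the alkyne is inert.

Step 2
Reactants: 2 ethynyl epoxy alcohol
Product: 3 triethylsilyl ether of 2
Conditions: Et3SiCl, imidazole, CH2Cl2, 0 °C
Reagents that add atoms: chlorotriethylsilane CC[Si](Cl)(CC)CC
Why: Standard silylation masks the C6 hydroxyl as a primary triethylsilyl ether, so that it stays distinct from the C14 hydroxyl and can later be oxidised directly.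

Step 3
Reactants: 4 prop-2-yn-1-ol; 5 allylmagnesium bromide
Product: 7 (2Z)-2-(iodomethylidene)pent-4-en-1-ol, via cyclic alkenylmagnesium alkoxide 6 (not isolated)
Conditions: 5 (2.5 equiv), CuI (10 mol %), Et2O, −10 °C to rt; then I2, THF, −40 °C to rt; aq NH4Cl
Reagents that add atoms: iodine II
Why: CuI-catalysed anti-carbomagnesiation of the propargyl alkoxide (Duboudin reaction) gives the chelated alkenylmagnesium 6, whose iodinolysis with retention places iodine cis to the hydroxymethyl group.

Step 4
Reactants: 3 triethylsilyl ether; 7 Z-iodide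
Product: 8 enyne allylic alcohol
Conditions: Pd(PPh3)2Cl2 (3 mol %), CuI (6 mol %), Et3N, THF, rt
Reagents that add atoms: none
Why: Sonogashira coupling of the terminal alkyne with the alkenyl iodide forms C1–C2 with retention of the olefin geometry under mild conditions that should spare the propargylic epoxide.

Step 5
Reactants: 8 enyne allylic alcohol
Product: 9 bis-epoxy alkyne alcohol
Conditions: Ti(OiPr)4 (20 mol %), L-(+)-diethyl tartrate (24 mol %), tBuOOH, 4 Å MS, CH2Cl2, −20 °C
Reagents that add atoms: tert-butyl hydroperoxide CC(C)(C)OO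
Why: A second Sharpless asymmetric epoxidation, directed by the free C14 allylic hydroxyl, reaches only the C1=C10 olefin and with the L-(+)-tartrate sets 1R,10S, while the terminal alkene and the silyl-protected side do not react.

Step 6
Reactants: 9 bis-epoxy alkyne alcohol
Product: 10 bis-silyl ether
Conditions: tBuPh2SiCl, imidazole, DMAP (cat.), DMF, rt
Reagents that add atoms: tert-butyl(chloro)diphenylsilane CC(C)(C)[Si](Cl)(c1ccccc1)c1ccccc1
Why: Silylation gives a robust tert-butyldiphenylsilyl ether on C14–OH that should last to the final step.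

Step 7
Reactants: 10 bis-silyl ether
Product: 11 Z-alkene
Conditions: H2 (1 atm), Pd/CaCO3 poisoned with Pb(OAc)2, quinoline, EtOAc, rt
Reagents that add atoms: none
Why: Lindlar semihydrogenation adds H2 syn to the alkyne and gives the 2Z olefin, since the alkyne is reduced much faster than the terminal alkene or the hindered cis-alkene product.

Step 8
Reactants: 11 Z-alkene
Product: 13 epoxy aldehyde, via primary alcohol 12 (not isolated)
Conditions: (COCl)2, DMSO, CH2Cl2, −78 to −30 °C; Et3N, −78 °C to rt
Reagents that add atoms: none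
Why: Under Swern conditions a primary triethylsilyl ether is cleaved and oxidised in one pot to the aldehyde, while the tert-butyldiphenylsilyl ether and both epoxides survive.

Step 9
Reactants: 13 epoxy aldehyde; 14 3-chloroprop-1-yne
Product: 16 propargylic alcohol (6S), via 3-chloro-1-lithiopropyne 15 (not isolated)
Conditions: 14, n-BuLi, THF, −78 °C; then 13, −78 °C; aq NH4Cl
Reagents that add atoms: none
Why: 1,2-Addition of the lithium acetylide to the α,β-epoxy aldehyde should follow the polar Felkin–Anh model (epoxide C–O anti to the nucleophile) and give the 6S carbinol, erythro to the epoxide.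

Step 10
Reactants: 16 propargylic alcohol
Product: 17 triethylsilyl ether of 16
Conditions: Et3SiCl, imidazole, CH2Cl2, 0 °C
Reagents that add atoms: chlorotriethylsilane CC[Si](Cl)(CC)CC
Why: Silylation protects C6–OH as a poor leaving group next to the propargylic position, so that the organochromium reagent of step 12 does not eliminate.

Step 11
Reactants: 17 triethylsilyl ether
Product: 19 C8 aldehyde, via terminal diol 18 (not isolated)
Conditions: OsO4 (2 mol %), NaIO4, 2,6-lutidine, dioxane/H2O, rt; used crude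
Reagents that add atoms: sodium periodate [Na+].[O-]I(=O)(=O)=O
Why: Lemieux–Johnson oxidation cleaves the only unhindered, electron-rich olefin, because the 2Z olefin flanked by two epoxides and the alkyne react far more slowly, and the labile β,γ-epoxy aldehyde meets no base.

Step 12
Reactants: 19 C8 aldehyde
Product: 21 macrocyclic allenol (8S), via propargylchromium dichloride 20 (not isolated)
Conditions: CrCl2 (8 equiv), THF/DMF, rt, slow addition of 19, final 2 mM
Reagents that add atoms: none
Why: In this Nozaki–Hiyama allenylation the propargylchromium reagent adds through its γ-carbon C7 (SE2′, six-membered cyclic transition state) to the aldehyde, closing the ten-membered ring and creating the allene, and the 8S carbinol is planned from the arrangement in which C5 and C9 sit on the same face of the allene plane with the C6 silyloxy group in that plane.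

Step 13
Reactants: 21 macrocyclic allenol
Product: 22 C8 methacrylate
Conditions: methacrylic anhydride, Et3N, DMAP, CH2Cl2, 0 °C
Reagents that add atoms: methacrylic anhydride C=C(C)C(=O)OC(=O)C(C)=C
Why: DMAP-catalysed acylation of the secondary alcohol installs the methacrylate with retention at C8.

Step 14
Reactants: 22 C8 methacrylate
Product: 23 C6 alcohol
Conditions: HF·pyridine, pyridine, THF, 0 °C
Reagents that add atoms: none
Why: Buffered HF·pyridine removes the secondary triethylsilyl ether selectively, because the primary tert-butyldiphenylsilyl ether is far more robust.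

Step 15
Reactants: 23 C6 alcohol
Product: 25 tert-butyl peroxyoxalate, via chlorooxoacetate ester 24 (not isolated)
Conditions: (COCl)2, pyridine, CH2Cl2, −40 °C; evaporate cold; tBuOOH, pyridine, pentane/CH2Cl2, −30 °C; used at once
Reagents that add atoms: oxalyl chloride O=C(Cl)C(Cl)=O; tert-butyl hydroperoxide CC(C)(C)OO
Why: Acylation of the C6 alcohol by oxalyl chloride and of tert-butyl hydroperoxide by the resulting acid chloride is the standard synthesis of mixed peroxyoxalates and places C12 on O6.

Step 16
Reactants: 25 tert-butyl peroxyoxalate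
Product: 28 silyl-protected target, via alkoxycarbonyl radical 26 (not isolated), via allyl radical 27 (not isolated)
Conditions: Cu(OAc)2 (1.5 equiv), MeCN/benzene, 55 °C, degassed, slow addition of 25, final 3 mM
Reagents that add atoms: copper diacetate CC(=O)[O-].CC(=O)[O-].[Cu+2]
Why: Proposed new method: thermal O–O homolysis of the peroxyoxalate with loss of CO2 gives the alkoxycarbonyl radical 26, which adds to the central allene carbon C11 to give the allyl radical 27 (C7–C11–C13); Cu(OAc)2 oxidises 27 with acetate transfer at C13, and the monovalent copper so formed reduces the tert-butoxyl radical and returns to the divalent state. The closest known reaction types are the alkoxycarbonyl radical cyclisation of Se-phenyl selenocarbonates onto alkynes and the Kharasch–Sosnovsky capture of allyl radicals by divalent copper carboxylates. The butenolide closes in a 5-exo mode on the C11=C13 π bond, whose lobes lie in the plane of C6 and C8. No stereocentre is created: C6 is untouched and the C7=C11 geometry is fixed by the five-membered ring. The step needs ring closure at C11 to outrun decarboxylation of 26 and its 6-exo addition to C3, which the short planar tether and high dilution favour, and it needs acetate delivery at the primary C13 instead of the fully substituted C7, which sterics and the conjugated butenolide as the thermodynamic allylic acetate should secure. Divalent copper oxidises acyl-type radicals only slowly, so 26 should cyclise before it is intercepted.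

Step 17
Reactants: 28 silyl-protected target
Product: 29 target CNP0207684.1
Conditions: Bu4NF, AcOH, THF, 0 °C to rt
Reagents that add atoms: none
Why: Fluoride desilylation buffered with acetic acid should free C14–OH without acyl migration or epoxide opening.

Compound list
1 | (Z)-3-methylpent-2-en-4-yn-1-ol | C#C/C(C)=C\CO | starting material
2 | [(2S,3R)-3-ethynyl-3-methyloxiran-2-yl]methanol | C#C[C@@]1(C)O[C@H]1CO | intermediate
3 | triethyl{[(2S,3R)-3-ethynyl-3-methyloxiran-2-yl]methoxy}silane | C#C[C@@]1(C)O[C@H]1CO[Si](CC)(CC)CC | intermediate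
4 | prop-2-yn-1-ol | C#CCO | starting material
5 | allylmagnesium bromide | C=CC[Mg]Br | starting material
6 | cyclic alkenylmagnesium alkoxide (4-allyl-2,5-dihydro-1,2-oxamagnesole) | C=CCC1=C[Mg]OC1 | intermediate (not isolated)
7 | (2Z)-2-(iodomethylidene)pent-4-en-1-ol | OC/C(CC=C)=C\I | intermediate
8 | (2Z)-2-allyl-5-[(2R,3S)-2-methyl-3-(triethylsilyloxymethyl)oxiran-2-yl]pent-2-en-4-yn-1-ol | CC[Si](CC)(CC)OC[C@@H]1O[C@]1(C)C#C/C=C(\CO)CC=C | intermediate
9 | [(2S,3R)-2-allyl-3-{[(2R,3S)-2-methyl-3-(triethylsilyloxymethyl)oxiran-2-yl]ethynyl}oxiran-2-yl]methanol | CC[Si](CC)(CC)OC[C@@H]1O[C@]1(C)C#C[C@H]1O[C@]1(CO)CC=C | intermediate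
10 | tert-butyl{[(2S,3R)-2-allyl-3-{[(2R,3S)-2-methyl-3-(triethylsilyloxymethyl)oxiran-2-yl]ethynyl}oxiran-2-yl]methoxy}diphenylsilane | CC[Si](CC)(CC)OC[C@@H]1O[C@]1(C)C#C[C@H]1O[C@]1(CO[Si](c2ccccc2)(c3ccccc3)C(C)(C)C)CC=C | intermediate
11 | tert-butyl{[(2S,3R)-2-allyl-3-{(Z)-2-[(2R,3S)-2-methyl-3-(triethylsilyloxymethyl)oxiran-2-yl]ethenyl}oxiran-2-yl]methoxy}diphenylsilane | CC[Si](CC)(CC)OC[C@@H]1O[C@]1(C)/C=C\[C@H]1O[C@]1(CO[Si](c2ccccc2)(c3ccccc3)C(C)(C)C)CC=C | intermediate
12 | [(2S,3R)-3-{(Z)-2-[(2R,3S)-3-allyl-3-(tert-butyldiphenylsilyloxymethyl)oxiran-2-yl]ethenyl}-3-methyloxiran-2-yl]methanol | OC[C@@H]1O[C@]1(C)/C=C\[C@H]1O[C@]1(CO[Si](c2ccccc2)(c3ccccc3)C(C)(C)C)CC=C | intermediate (not isolated)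
13 | (2R,3R)-3-{(Z)-2-[(2R,3S)-3-allyl-3-(tert-butyldiphenylsilyloxymethyl)oxiran-2-yl]ethenyl}-3-methyloxirane-2-carbaldehyde | O=C[C@@H]1O[C@]1(C)/C=C\[C@H]1O[C@]1(CO[Si](c2ccccc2)(c3ccccc3)C(C)(C)C)CC=C | intermediate
14 | 3-chloroprop-1-yne | C#CCCl | starting material
15 | 3-chloro-1-lithiopropyne | [Li]C#CCCl | intermediate (not isolated)
16 | (1S)-1-[(2S,3R)-3-{(Z)-2-[(2R,3S)-3-allyl-3-(tert-butyldiphenylsilyloxymethyl)oxiran-2-yl]ethenyl}-3-methyloxiran-2-yl]-4-chlorobut-2-yn-1-ol | ClCC#C[C@H](O)[C@@H]1O[C@]1(C)/C=C\[C@H]1O[C@]1(CO[Si](c2ccccc2)(c3ccccc3)C(C)(C)C)CC=C | intermediate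
17 | triethylsilyl ether of 16 at the (1S)-carbinol (C6) | ClCC#C[C@H](O[Si](CC)(CC)CC)[C@@H]1O[C@]1(C)/C=C\[C@H]1O[C@]1(CO[Si](c2ccccc2)(c3ccccc3)C(C)(C)C)CC=C | intermediate
18 | terminal 1,2-diol of 17 (CH2–CH(OH)–CH2OH in place of the allyl group, both epimers at the new carbinol) | ClCC#C[C@H](O[Si](CC)(CC)CC)[C@@H]1O[C@]1(C)/C=C\[C@H]1O[C@]1(CO[Si](c2ccccc2)(c3ccccc3)C(C)(C)C)CC(O)CO | intermediate (not isolated)
19 | {(2S,3R)-2-(tert-butyldiphenylsilyloxymethyl)-3-[(Z)-2-{(2R,3S)-3-[(1S)-4-chloro-1-(triethylsilyloxy)but-2-yn-1-yl]-2-methyloxiran-2-yl}ethenyl]oxiran-2-yl}acetaldehyde | ClCC#C[C@H](O[Si](CC)(CC)CC)[C@@H]1O[C@]1(C)/C=C\[C@H]1O[C@]1(CO[Si](c2ccccc2)(c3ccccc3)C(C)(C)C)CC=O | intermediate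
20 | propargylchromium dichloride of 19 (CrCl2 in place of the chlorine at C13) | Cl[Cr](Cl)CC#C[C@H](O[Si](CC)(CC)CC)[C@@H]1O[C@]1(C)/C=C\[C@H]1O[C@]1(CO[Si](c2ccccc2)(c3ccccc3)C(C)(C)C)CC=O | intermediate (not isolated)
21 | macrocyclic allenol, 1R,4R,5S,6S,8S,10S: ten-membered ring C1–C10 with 1,10- and 4,5-epoxides, 2Z olefin, C4 methyl, C10 CH2OSiPh2tBu, C6 OSiEt3, C8 OH and exocyclic allene C7=C11=C13H2 | O[C@H]1C[C@@]2(CO[Si](c3ccccc3)(c4ccccc4)C(C)(C)C)O[C@@H]2/C=C\[C@@]2(C)O[C@H]2[C@@H](O[Si](CC)(CC)CC)C1=C=C | intermediate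
22 | 8-O-methacryloyl derivative of 21 | C=C(C)C(=O)O[C@H]1C[C@@]2(CO[Si](c3ccccc3)(c4ccccc4)C(C)(C)C)O[C@@H]2/C=C\[C@@]2(C)O[C@H]2[C@@H](O[Si](CC)(CC)CC)C1=C=C | intermediate
23 | 6-hydroxy allene: 22 with free C6–OH (6S) | C=C(C)C(=O)O[C@H]1C[C@@]2(CO[Si](c3ccccc3)(c4ccccc4)C(C)(C)C)O[C@@H]2/C=C\[C@@]2(C)O[C@H]2[C@@H](O)C1=C=C | intermediate
24 | 6-O-chlorooxoacetyl ester of 23 | C=C(C)C(=O)O[C@H]1C[C@@]2(CO[Si](c3ccccc3)(c4ccccc4)C(C)(C)C)O[C@@H]2/C=C\[C@@]2(C)O[C@H]2[C@@H](OC(=O)C(=O)Cl)C1=C=C | intermediate (not isolated)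
25 | 6-O-[(tert-butylperoxy)oxalyl] ester of 23 (mixed peroxyoxalate) | C=C(C)C(=O)O[C@H]1C[C@@]2(CO[Si](c3ccccc3)(c4ccccc4)C(C)(C)C)O[C@@H]2/C=C\[C@@]2(C)O[C@H]2[C@@H](OC(=O)C(=O)OOC(C)(C)C)C1=C=C | intermediate
26 | alkoxycarbonyl radical on O6 | C=C(C)C(=O)O[C@H]1C[C@@]2(CO[Si](c3ccccc3)(c4ccccc4)C(C)(C)C)O[C@@H]2/C=C\[C@@]2(C)O[C@H]2[C@@H](O[C]=O)C1=C=C | intermediate (not isolated)
27 | butenolide allyl radical (spin on C13 and C7) | C=C(C)C(=O)O[C@H]1C[C@@]2(CO[Si](c3ccccc3)(c4ccccc4)C(C)(C)C)O[C@@H]2/C=C\[C@@]2(C)O[C@H]2[C@H]2OC(=O)C([CH2])=C12 | intermediate (not isolated)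
28 | 14-O-tert-butyldiphenylsilyl ether of the target, 1R,4R,5S,6S,8S,10S | C=C(C)C(=O)O[C@H]1C[C@@]2(CO[Si](c3ccccc3)(c4ccccc4)C(C)(C)C)O[C@@H]2/C=C\[C@@]2(C)O[C@H]2[C@H]2OC(=O)C(COC(C)=O)=C12 | intermediate
29 | CNP0207684.1, (1R,4R,5S,6S,8S,10S)-13-acetoxy-1,10:4,5-diepoxy-14-hydroxy-8-methacryloyloxygermacra-2Z,7(11)-dien-6,12-olide | C=C(C)C(=O)O[C@H]1C[C@@]2(CO)O[C@@H]2/C=C\[C@@]2(C)O[C@H]2[C@H]2OC(=O)C(COC(C)=O)=C12 | target

Total step count: 17. Longest linear sequence: 16 steps (steps 1, 2 and 4–17, from compound 1).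

Steps most likely to fail

1. Step 16 (Proposed new method). The alkoxycarbonyl radical may lose CO2 or add to the C2=C3 olefin before it reaches C11, or the allyl radical may be acetoxylated at C7 or dimerise. The fallback uses known chemistry and sets out from compound 23. Chlorocyclocarbonylation of the 2,3-allenol with PdCl2 (5 mol %), CuCl2 and CO (1 atm) in THF buffered with MgO should give the 13-chloro butenolide F1, in which the lactone carbonyl comes from CO. Displacement of the allylic chloride with CsOAc in DMF then gives compound 28, where the route is rejoined.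

2. Step 12. The ring-closing addition may show poor facial selectivity at C8 and favour the 8R carbinol. The fallback sets out from compound 19. The ring closure is run as in step 12 and the 8R-epimeric allenol F2 is carried on. Mitsunobu esterification with methacrylic acid (PPh3, diisopropyl azodicarboxylate, toluene, 0 °C) inverts C8 and installs the ester in one operation, returning at compound 22, so that both epimers converge.

3. Step 9. Chelation of lithium between the aldehyde and epoxide oxygens may erode the Felkin–Anh preference and give much of the 6R epimer. The fallback sets out from compound 13. The acetylide is added as in step 9 without regard to selectivity, and the epimer mixture is oxidised with Dess–Martin periodinane to the epoxy ynone F3. Corey–Bakshi–Shibata reduction with the (R)-methyl oxazaborolidine and catecholborane at −78 °C (alkyne as the small group) should then give compound 16 under reagent control.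

Further compounds
F1 | step 16 | 13-chloro analogue of 28 (chloromethyl butenolide, 14-O-tert-butyldiphenylsilyl, 8-O-methacryloyl) | C=C(C)C(=O)O[C@H]1C[C@@]2(CO[Si](c3ccccc3)(c4ccccc4)C(C)(C)C)O[C@@H]2/C=C\[C@@]2(C)O[C@H]2[C@H]2OC(=O)C(CCl)=C12
F2 | step 12 | 8R epimer of macrocyclic allenol 21 | O[C@@H]1C[C@@]2(CO[Si](c3ccccc3)(c4ccccc4)C(C)(C)C)O[C@@H]2/C=C\[C@@]2(C)O[C@H]2[C@@H](O[Si](CC)(CC)CC)C1=C=C
F3 | step 9 | epoxy ynone, 16 with C6 as ketone | ClCC#CC(=O)[C@@H]1O[C@]1(C)/C=C\[C@H]1O[C@]1(CO[Si](c2ccccc2)(c3ccccc3)C(C)(C)C)CC=C
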